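**Plan**

- Retrosynthesis: remove the two formyl groups and the MOM and silyl groups; cut C1′–isobutyl (conjugate addition) and C1=C1′ (aldol condensation) back to ketol 12; cut C4–CH3 (MeLi) back to the bicyclic 1,3-dione 9; then cut C1–C10 and C3–C4 of ring A together, which leaves the ring-B enoate 5 and methyl acetoacetate 6.
- Feature that allows the double cut: in ring A the oxygen-bearing C4 and the quaternary C10 are 1,3-related through the ring-fusion carbon C5, so C4–C5=C10 is a β,β-disubstituted acrylate (1,3-dielectrophile), and C1–C2–C3 with a temporary C2 carbonyl is an acetone 1,3-dianion (1,3-dinucleophile).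
- Forward: ring B from (S)-carvone (steps 1–3); ring A by a Michael–Claisen [3+3] annulation (step 4); C4 methyl carbinol (steps 5–6); side chain on C1 through the C2 ketone, then removal of the C2 oxygen (steps 8–12); arene formylation and deprotection (steps 13–14).
- Stereochemistry: C7 is bought with carvone; C10 and C5 are relayed from it in the key step; C4 (MeLi anti to the axial C10 methyl), C1′ (β-face cuprate attack on the Z-enone) and C1 (β-face hydrogenation) follow by substrate control from the rigid trans-decalin.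

Key step: step 4

Remark: eudesmane numbering is used throughout (decalin C1–C10; C14 = methyl on C10; C15 = methyl on C4; C11 = carbinol carbon on C7; C1′ = benzylic carbon); "α" is the face of the C10 methyl group.

**Step 1**
Reactants: 1 (S)-(+)-carvone
Product: 3 (5S)-2-methyl-5-(prop-1-en-2-yl)cyclohex-1-en-1-yl trifluoromethanesulfonate, via lithium enolate 2 (not isolated)
Conditions: LiBH(s-Bu)3, THF, −78 °C; then PhNTf2, −78 °C → rt
Reagents that add atoms: N-phenylbis(trifluoromethanesulfonimide), O=S(=O)(N(c1ccccc1)S(=O)(=O)C(F)(F)F)C(F)(F)F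
Why: Conjugate hydride reduction of the enone gives the tetrasubstituted enolate regiospecifically and O-triflation traps it; the carvone stereocentre (future C7) is not touched.

**Step 2**
Reactants: 3 (5S)-2-methyl-5-(prop-1-en-2-yl)cyclohex-1-en-1-yl trifluoromethanesulfonate
Product: 4 (5S)-5-(2-hydroxypropan-2-yl)-2-methylcyclohex-1-en-1-yl trifluoromethanesulfonate
Conditions: Co(acac)2 (cat.), PhSiH3, O2 (1 atm), THF, rt
Reagents that add atoms: dioxygen, O=O
Why: Mukaiyama hydration: hydrogen-atom transfer to the 1,1-disubstituted alkene gives the tertiary radical, which is trapped by O2 and reduced to the Markovnikov tertiary alcohol, while the fully substituted enol triflate alkene should not accept a hydrogen atom; no stereocentre is formed.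

**Step 3**
Reactants: 4 (5S)-5-(2-hydroxypropan-2-yl)-2-methylcyclohex-1-en-1-yl trifluoromethanesulfonate
Product: 5 methyl (5S)-5-(2-hydroxypropan-2-yl)-2-methylcyclohex-1-ene-1-carboxylate
Conditions: Pd(OAc)2 (cat.), dppp, CO (1 atm), MeOH, Et3N, DMF, 70 °C
Reagents that add atoms: carbon monoxide, [C-]#[O+]; methanol, CO
Why: Palladium-catalysed methoxycarbonylation of a vinyl triflate (oxidative addition, CO insertion, methanolysis) installs the future C4 as a carboxyl carbon; no stereocentre changes.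

**Step 4**
Reactants: 5 methyl (5S)-5-(2-hydroxypropan-2-yl)-2-methylcyclohex-1-ene-1-carboxylate; 6 methyl acetoacetate
Product: 9 (4aR,7S,8aS)-7-(2-hydroxypropan-2-yl)-4a-methylhexahydronaphthalene-1,3(2H,4H)-dione, via Michael adduct 7 (not isolated), via dione ester 8 (not isolated)
Conditions: NaOMe (2.5 equiv), MeOH, 90 °C (sealed); then aq. KOH, reflux; then 2 M HCl to pH 2, 50 °C
Reagents that add atoms: none
Why: The sodium enolate of 6 adds through its central carbon (future C1) to the β-carbon of enoate 5 (future C10) in a reversible Michael step; the γ-methyl carbon of adduct 7 (future C3) then closes ring A by a Claisen (Dieckmann-type) condensation onto the ring ester carbonyl (future C4), a 6-(enolendo)-exo-trig acyl substitution that expels methoxide, and irreversible deprotonation of dione ester 8 pulls the unfavourable first step forward before saponification and decarboxylation remove the C1 ester. The closest known reaction type is the Michael–Claisen [3+3] synthesis of cyclohexane-1,3-diones from acetoacetate and an α,β-unsaturated ester, together with the dimedone synthesis, in which a quaternary β-carbon is formed in the same way. C10 is set from C7: because the Michael step is reversible, the adduct that should accumulate and cyclise is the one whose ring-B chair has the C7 hydroxypropyl group, the new C1 chain and the C5 ester all equatorial and the methyl axial, that is, the chain trans to the C7 substituent. C5 is α to the new C4 carbonyl and should equilibrate during the acidic decarboxylation to the trans ring fusion, as in 4-oxo trans-decalins. Regiochemistry is fixed by the substrate, since the only ester within reach of the γ-carbanion is the one on C5 and the acceptor has no ketone for a competing aldol closure. The selectivity the step needs is the C10 configuration; the C10 epimer (cis-fused) is the expected by-product and stays a separable diastereomer because C7 is never epimerised.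

**Step 5**
Reactants: 9 (4aR,7S,8aS)-7-(2-hydroxypropan-2-yl)-4a-methylhexahydronaphthalene-1,3(2H,4H)-dione
Product: 10 (4aR,7S,8aS)-3-[(tert-butyldimethylsilyl)oxy]-7-(2-hydroxypropan-2-yl)-4a-methyl-4a,5,6,7,8,8a-hexahydronaphthalen-1(4H)-one
Conditions: t-BuMe2SiCl, imidazole, DMF, 0 °C → rt
Reagents that add atoms: tert-butyldimethylsilyl chloride, CC(C)(C)[Si](C)(C)Cl
Why: O-silylation of the 1,3-dione enol should take place on the less hindered C2 oxygen (flanked by two CH2 groups) and not on the C4 oxygen next to the ring fusion, which leaves C4 as the only carbonyl (a vinylogous silyl ester as in Stork–Danheiser chemistry); no stereocentre is formed.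

**Step 6**
Reactants: 10 (4aR,7S,8aS)-3-[(tert-butyldimethylsilyl)oxy]-7-(2-hydroxypropan-2-yl)-4a-methyl-4a,5,6,7,8,8a-hexahydronaphthalen-1(4H)-one
Product: 12 (4R,4aS,6S,8aR)-4-hydroxy-6-(2-hydroxypropan-2-yl)-4,8a-dimethyloctahydronaphthalen-2(1H)-one, via dilithium alkoxide 11 (not isolated)
Conditions: MeLi (3.5 equiv), THF, −78 °C; then AcOH, Bu4NF, THF, 0 °C
Reagents that add atoms: methyllithium, [Li]C
Why: 1,2-Addition of MeLi to the C4 carbonyl of the vinylogous silyl ester (Stork–Danheiser-type addition) should come from the β-face, because the axial C10 methyl is 1,3-diaxial to the α-trajectory, so the new methyl is equatorial and the C4 hydroxyl axial and cis to the C10 methyl; buffered fluoride then frees the C2 ketone without ionising the tertiary allylic alcohol.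

**Step 7**
Reactants: 13 2,4,6-trihydroxybenzaldehyde
Product: 14 2,4,6-tris(methoxymethoxy)benzaldehyde
Conditions: NaH, MeOCH2Cl, DMF, 0 °C → rt
Reagents that add atoms: chloromethyl methyl ether, COCCl
Why: Williamson-type O-alkylation of the three phenoxides gives MOM acetals that survive the organometallic steps, direct the later ortho-lithiations and leave under mild acid; no stereocentre is involved.

**Step 8**
Reactants: 12 (4R,4aS,6S,8aR)-4-hydroxy-6-(2-hydroxypropan-2-yl)-4,8a-dimethyloctahydronaphthalen-2(1H)-one; 14 2,4,6-tris(methoxymethoxy)benzaldehyde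
Product: 16 (1Z,4R,4aS,6S,8aS)-4-hydroxy-6-(2-hydroxypropan-2-yl)-4,8a-dimethyl-1-[2,4,6-tris(methoxymethoxy)benzylidene]octahydronaphthalen-2(1H)-one, via aldol adduct 15 (not isolated)
Conditions: LiN(i-Pr)2 (3.3 equiv), THF, −78 °C; 14, −78 → −30 °C; AcOH; then pyridinium p-toluenesulfonate (cat.), CH2Cl2, 25 °C
Reagents that add atoms: none
Why: Directed aldol condensation: with both hydroxyls deprotonated, kinetic enolisation should occur at C1, away from the C4 alkoxide, the C1 enolate adds to 14, and E1 dehydration through the strongly stabilised benzylic cation gives the thermodynamic Z-alkene with the aryl group on the carbonyl side, away from the quaternary C10.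

**Step 9**
Reactants: 16 (1Z,4R,4aS,6S,8aS)-4-hydroxy-6-(2-hydroxypropan-2-yl)-4,8a-dimethyl-1-[2,4,6-tris(methoxymethoxy)benzylidene]octahydronaphthalen-2(1H)-one
Product: 17 (1Z,4R,4aS,6S,8aS)-4,8a-dimethyl-1-[2,4,6-tris(methoxymethoxy)benzylidene]-4-[(trimethylsilyl)oxy]-6-{2-[(trimethylsilyl)oxy]propan-2-yl}octahydronaphthalen-2(1H)-one
Conditions: 1-(trimethylsilyl)imidazole, CH2Cl2, 40 °C
Reagents that add atoms: 1-(trimethylsilyl)imidazole, C[Si](C)(C)n1ccnc1
Why: Neutral silyl transfer caps both tertiary alcohols without acid (the aryl MOM ethers are safe), removes the acidic protons before the Grignard step and places a bulky group on the α-face of ring A; no stereocentre is formed.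

**Step 10**
Reactants: 17 (1Z,4R,4aS,6S,8aS)-4,8a-dimethyl-1-[2,4,6-tris(methoxymethoxy)benzylidene]-4-[(trimethylsilyl)oxy]-6-{2-[(trimethylsilyl)oxy]propan-2-yl}octahydronaphthalen-2(1H)-one
Product: 19 (4R,4aS,6S,8aS)-4,8a-dimethyl-1-{(1S)-3-methyl-1-[2,4,6-tris(methoxymethoxy)phenyl]butyl}-4-[(trimethylsilyl)oxy]-6-{2-[(trimethylsilyl)oxy]propan-2-yl}-3,4,4a,5,6,7,8,8a-octahydronaphthalen-2-yl trifluoromethanesulfonate, via magnesium enolate 18 (not isolated)
Conditions: i-BuMgBr (1.5 equiv), CuBr·SMe2 (0.2 equiv), THF, −40 °C; then N-(5-chloropyridin-2-yl)triflimide, −40 → 0 °C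
Reagents that add atoms: isobutylmagnesium bromide, CC(C)C[Mg]Br; N-(5-chloropyridin-2-yl)-N-(trifluoromethylsulfonyl)trifluoromethanesulfonamide, O=S(=O)(N(c1ccc(Cl)cn1)S(=O)(=O)C(F)(F)F)C(F)(F)F
Why: Copper-catalysed conjugate addition to the exocyclic enone sets C1′: the α-face of the C1=C1′ bond is shielded by the axial C10 methyl (and the axial C4 silyloxy group), so isobutyl should add from the β-face of the Z-alkene and give the (S)-benzylic carbon, and the regiodefined enolate is trapped on oxygen as the triflate.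

**Step 11**
Reactants: 19 the enol triflate of step 10
Product: 20 (4R,4aS,6S,8aS)-4,8a-dimethyl-1-{(1S)-3-methyl-1-[2,4,6-tris(methoxymethoxy)phenyl]butyl}-4-[(trimethylsilyl)oxy]-6-{2-[(trimethylsilyl)oxy]propan-2-yl}-3,4,4a,5,6,7,8,8a-octahydronaphthalene
Conditions: Pd(OAc)2 (cat.), PPh3, HCO2H, n-Bu3N, DMF, 60 °C
Reagents that add atoms: none
Why: Palladium-catalysed formate reduction of a vinyl triflate (oxidative addition, formate-to-hydride exchange with loss of CO2, reductive elimination) replaces C2–OTf by C2–H and so removes the helper oxygen; no stereocentre is formed.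

**Step 12**
Reactants: 20 the C1=C2 alkene of step 11
Product: 21 (1R,4R,4aS,6S,8aR)-4,8a-dimethyl-1-{(1S)-3-methyl-1-[2,4,6-tris(methoxymethoxy)phenyl]butyl}-4-[(trimethylsilyl)oxy]-6-{2-[(trimethylsilyl)oxy]propan-2-yl}decahydronaphthalene
Conditions: H2 (40 bar), 10% Pd/C, EtOAc, 40 °C
Reagents that add atoms: none
Why: Heterogeneous hydrogenation should deliver both hydrogens to the β-face of the C1=C2 bond, opposite the axial C10 methyl and C4 silyloxy groups, which sets C1 with its hydrogen β (axial) and the side chain equatorial.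

**Step 13**
Reactants: 21 the saturated bis-silyl ether of step 12
Product: 24 5-{(1S)-1-[(1R,4R,4aS,6S,8aR)-4,8a-dimethyl-4-[(trimethylsilyl)oxy]-6-{2-[(trimethylsilyl)oxy]propan-2-yl}decahydronaphthalen-1-yl]-3-methylbutyl}-2,4,6-tris(methoxymethoxy)benzene-1,3-dicarbaldehyde, via mono-hemiaminal 22 (not isolated), via bis-hemiaminal 23 (not isolated)
Conditions: n-BuLi, TMEDA, THF, 0 °C; DMF, −78 → 0 °C; n-BuLi, 0 °C; DMF; then H2O
Reagents that add atoms: N,N-dimethylformamide, CN(C)C=O
Why: Directed ortho-metalation: each remaining ring C–H lies between two OMOM groups and is lithiated by n-BuLi, and DMF traps each aryllithium as a lithium hemiaminal that tolerates the second lithiation and gives the aldehyde on work-up; no stereocentre is formed.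

**Step 14**
Reactants: 24 the protected dialdehyde of step 13
Product: 25 5-{(1S)-1-[(1R,4R,4aS,6S,8aR)-4-hydroxy-6-(2-hydroxypropan-2-yl)-4,8a-dimethyldecahydronaphthalen-1-yl]-3-methylbutyl}-2,4,6-trihydroxybenzene-1,3-dicarbaldehyde (target)
Conditions: HCl (1 M), MeOH/THF, 25 °C
Reagents that add atoms: none
Why: Acid-catalysed acetal exchange in methanol cleaves the three MOM ethers (helped by hydrogen bonding to the ortho formyl groups) and the two trimethylsilyl ethers under conditions mild enough to keep both tertiary alcohols; no stereocentre is touched.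

**Compound list**

1 | (S)-(+)-carvone, (5S)-2-methyl-5-(prop-1-en-2-yl)cyclohex-2-en-1-one | CC1=CC[C@@H](CC1=O)C(C)=C | starting material
2 | lithium (5S)-2-methyl-5-(prop-1-en-2-yl)cyclohex-1-en-1-olate | CC1=C(O[Li])C[C@H](CC1)C(C)=C | intermediate (not isolated)
3 | (5S)-2-methyl-5-(prop-1-en-2-yl)cyclohex-1-en-1-yl trifluoromethanesulfonate | CC1=C(OS(=O)(=O)C(F)(F)F)C[C@H](CC1)C(C)=C | intermediate
4 | (5S)-5-(2-hydroxypropan-2-yl)-2-methylcyclohex-1-en-1-yl trifluoromethanesulfonate | CC1=C(OS(=O)(=O)C(F)(F)F)C[C@H](CC1)C(C)(C)O | intermediate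
5 | methyl (5S)-5-(2-hydroxypropan-2-yl)-2-methylcyclohex-1-ene-1-carboxylate | COC(=O)C1=C(C)CC[C@@H](C1)C(C)(C)O | intermediate
6 | methyl acetoacetate (methyl 3-oxobutanoate) | COC(=O)CC(C)=O | starting material
7 | Michael adduct: methyl 5-(2-hydroxypropan-2-yl)-2-(1-methoxy-1,3-dioxobutan-2-yl)-2-methylcyclohexane-1-carboxylate (C10 and C7 as drawn, C5 and C1 not fixed) | COC(=O)C1C[C@@H](C(C)(C)O)CC[C@]1(C)C(C(C)=O)C(=O)OC | intermediate (not isolated)
8 | dione ester: methyl 6-(2-hydroxypropan-2-yl)-8a-methyl-2,4-dioxodecahydronaphthalene-1-carboxylate (C10 and C7 as drawn) | COC(=O)C1C(=O)CC(=O)C2C[C@@H](C(C)(C)O)CC[C@]12C | intermediate (not isolated)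
9 | (4aR,7S,8aS)-7-(2-hydroxypropan-2-yl)-4a-methylhexahydronaphthalene-1,3(2H,4H)-dione (trans-fused) | C1C(=O)CC(=O)[C@H]2C[C@@H](C(C)(C)O)CC[C@]12C | intermediate
10 | (4aR,7S,8aS)-3-[(tert-butyldimethylsilyl)oxy]-7-(2-hydroxypropan-2-yl)-4a-methyl-4a,5,6,7,8,8a-hexahydronaphthalen-1(4H)-one | C1C(O[Si](C)(C)C(C)(C)C)=CC(=O)[C@H]2C[C@@H](C(C)(C)O)CC[C@]12C | intermediate
11 | dilithium alkoxide of the MeLi adduct of 10 (C4 methyl β, C4 oxygen α) | C1C(O[Si](C)(C)C(C)(C)C)=C[C@@](C)(O[Li])[C@H]2C[C@@H](C(C)(C)O[Li])CC[C@]12C | intermediate (not isolated)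
12 | (4R,4aS,6S,8aR)-4-hydroxy-6-(2-hydroxypropan-2-yl)-4,8a-dimethyloctahydronaphthalen-2(1H)-one | C1C(=O)C[C@@](C)(O)[C@H]2C[C@@H](C(C)(C)O)CC[C@]12C | intermediate
13 | 2,4,6-trihydroxybenzaldehyde | O=Cc1c(O)cc(O)cc1O | starting material
14 | 2,4,6-tris(methoxymethoxy)benzaldehyde | O=Cc1c(OCOC)cc(OCOC)cc1OCOC | intermediate
15 | aldol adduct of 12 (at C1) with 14, carbinol and C1 configuration not fixed | OC(c3c(OCOC)cc(OCOC)cc3OCOC)C1C(=O)C[C@@](C)(O)[C@H]2C[C@@H](C(C)(C)O)CC[C@]12C | intermediate (not isolated)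
16 | (1Z,4R,4aS,6S,8aS)-4-hydroxy-6-(2-hydroxypropan-2-yl)-4,8a-dimethyl-1-[2,4,6-tris(methoxymethoxy)benzylidene]octahydronaphthalen-2(1H)-one | COCOc3cc(OCOC)cc(OCOC)c3/C=C1\C(=O)C[C@@](C)(O)[C@H]2C[C@@H](C(C)(C)O)CC[C@]12C | intermediate
17 | bis(trimethylsilyl) ether of 16 | COCOc3cc(OCOC)cc(OCOC)c3/C=C1\C(=O)C[C@@](C)(O[Si](C)(C)C)[C@H]2C[C@@H](C(C)(C)O[Si](C)(C)C)CC[C@]12C | intermediate
18 | bromomagnesium C1=C2 enolate of the isobutyl adduct, C1′ (S) | CC(C)C[C@H](c3c(OCOC)cc(OCOC)cc3OCOC)C1=C(O[Mg]Br)C[C@@](C)(O[Si](C)(C)C)[C@H]2C[C@@H](C(C)(C)O[Si](C)(C)C)CC[C@]12C | intermediate (not isolated)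
19 | (4R,4aS,6S,8aS)-4,8a-dimethyl-1-{(1S)-3-methyl-1-[2,4,6-tris(methoxymethoxy)phenyl]butyl}-4-[(trimethylsilyl)oxy]-6-{2-[(trimethylsilyl)oxy]propan-2-yl}-3,4,4a,5,6,7,8,8a-octahydronaphthalen-2-yl trifluoromethanesulfonate | CC(C)C[C@H](c3c(OCOC)cc(OCOC)cc3OCOC)C1=C(OS(=O)(=O)C(F)(F)F)C[C@@](C)(O[Si](C)(C)C)[C@H]2C[C@@H](C(C)(C)O[Si](C)(C)C)CC[C@]12C | intermediate
20 | (4R,4aS,6S,8aS)-4,8a-dimethyl-1-{(1S)-3-methyl-1-[2,4,6-tris(methoxymethoxy)phenyl]butyl}-4-[(trimethylsilyl)oxy]-6-{2-[(trimethylsilyl)oxy]propan-2-yl}-3,4,4a,5,6,7,8,8a-octahydronaphthalene | CC(C)C[C@H](c3c(OCOC)cc(OCOC)cc3OCOC)C1=CC[C@@](C)(O[Si](C)(C)C)[C@H]2C[C@@H](C(C)(C)O[Si](C)(C)C)CC[C@]12C | intermediate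
21 | (1R,4R,4aS,6S,8aR)-4,8a-dimethyl-1-{(1S)-3-methyl-1-[2,4,6-tris(methoxymethoxy)phenyl]butyl}-4-[(trimethylsilyl)oxy]-6-{2-[(trimethylsilyl)oxy]propan-2-yl}decahydronaphthalene | CC(C)C[C@H](c3c(OCOC)cc(OCOC)cc3OCOC)[C@H]1CC[C@@](C)(O[Si](C)(C)C)[C@H]2C[C@@H](C(C)(C)O[Si](C)(C)C)CC[C@]12C | intermediate
22 | mono lithium hemiaminal (one ring position carries CH(OLi)NMe2) | CC(C)C[C@H](c3c(OCOC)c(C(O[Li])N(C)C)c(OCOC)cc3OCOC)[C@H]1CC[C@@](C)(O[Si](C)(C)C)[C@H]2C[C@@H](C(C)(C)O[Si](C)(C)C)CC[C@]12C | intermediate (not isolated)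
23 | bis lithium hemiaminal (both ring positions carry CH(OLi)NMe2) | CC(C)C[C@H](c3c(OCOC)c(C(O[Li])N(C)C)c(OCOC)c(C(O[Li])N(C)C)c3OCOC)[C@H]1CC[C@@](C)(O[Si](C)(C)C)[C@H]2C[C@@H](C(C)(C)O[Si](C)(C)C)CC[C@]12C | intermediate (not isolated)
24 | 5-{(1S)-1-[(1R,4R,4aS,6S,8aR)-4,8a-dimethyl-4-[(trimethylsilyl)oxy]-6-{2-[(trimethylsilyl)oxy]propan-2-yl}decahydronaphthalen-1-yl]-3-methylbutyl}-2,4,6-tris(methoxymethoxy)benzene-1,3-dicarbaldehyde | CC(C)C[C@H](c3c(OCOC)c(C=O)c(OCOC)c(C=O)c3OCOC)[C@H]1CC[C@@](C)(O[Si](C)(C)C)[C@H]2C[C@@H](C(C)(C)O[Si](C)(C)C)CC[C@]12C | intermediate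
25 | 5-{(1S)-1-[(1R,4R,4aS,6S,8aR)-4-hydroxy-6-(2-hydroxypropan-2-yl)-4,8a-dimethyldecahydronaphthalen-1-yl]-3-methylbutyl}-2,4,6-trihydroxybenzene-1,3-dicarbaldehyde | CC(C)C[C@H](c1c(O)c(C=O)c(O)c(C=O)c1O)[C@H]1CC[C@@](C)(O)[C@H]2C[C@@H](C(C)(C)O)CC[C@]12C | target

**Step count**

Total: 14 steps. Longest linear sequence: 13 steps (1–6 and 8–14, from carvone); step 7 is the one-step side branch.

**Steps most likely to fail**

Step 4. The Michael adduct at the fully substituted β-carbon may revert faster than the slow γ-deprotonation and Claisen closure, so that no dione forms. The adduct may also lose its acetyl group by retro-Claisen cleavage, or the chain may be delivered cis to the C7 substituent (poor facial selectivity at C10).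
Fallback: it sets out from 4 and comes back at 8, and swaps the polarity of the ring closure (ketone acceptor, malonate donor, as in the dimedone synthesis). Stille coupling of 4 with tributyl(1-ethoxyvinyl)stannane (Pd(PPh3)4, LiCl, dioxane, 90 °C) gives the enol ether 1-[(5S)-5-(2-hydroxypropan-2-yl)-2-methylcyclohex-1-en-1-yl]-1-ethoxyethene F1. Aqueous HCl hydrolyses it to the methyl ketone 1-[(5S)-5-(2-hydroxypropan-2-yl)-2-methylcyclohex-1-en-1-yl]ethan-1-one F2. Sodium dimethyl malonate (NaOMe, MeOH, reflux) adds to C10 of this more electrophilic enone to give the malonate Michael adduct F3. The acetyl methyl group of F3 then closes ring A by Claisen condensation onto a malonate ester and gives the same dione ester 8, which the hydrolysis and decarboxylation of step 4 convert to 9.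

Step 8. Enolisation may not be selective for C1 (competing C3 enolate, or retro-aldol opening of ring A through the C4 alkoxide), and the hindered, electron-rich aldehyde may add reversibly.
Fallback: it sets out from 9 and comes back at 16, and moves the condensation to the dione stage, where C3 is blocked between two carbonyls. The dianion of 9 (LiN(i-Pr)2, 3.3 equiv, THF, −78 °C) has C1 as its only methylene terminus and adds to 14; dehydration (pyridinium p-toluenesulfonate) gives the arylidene dione (4Z)-4-[2,4,6-tris(methoxymethoxy)benzylidene]-7-(2-hydroxypropan-2-yl)-4a-methylhexahydronaphthalene-1,3-dione F4. O-Silylation (t-BuMe2SiCl, imidazole, DMF) gives the linearly conjugated silyl dienol ether with the free C4 ketone F5. MeLi addition and buffered Bu4NF, as in step 6, give 16.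

Step 10. The deactivated, hindered arylidene ketone may undergo 1,2-addition or no addition, or the isobutyl group may be delivered with poor facial selectivity.
Fallback: it sets out from 17 and comes back at 20, and replaces conjugate addition by allylic substitution, which also removes the C2 oxygen. Reduction of 17 (NaBH4, CeCl3·7H2O, MeOH, −40 °C) from the open β-face gives the 2α-allylic alcohol F6. Esterification with picolinic acid (DCC, DMAP, CH2Cl2) gives the allylic picolinate F7. i-BuMgBr with CuBr·SMe2 (THF, −40 °C) then substitutes in the anti-SN2′ sense, delivers isobutyl to C1′ from the face opposite the axial leaving group (the β-face), and gives 20 directly.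

**Further compounds**

F1 | step 4 | 1-[(5S)-5-(2-hydroxypropan-2-yl)-2-methylcyclohex-1-en-1-yl]-1-ethoxyethene | CCOC(=C)C1=C(C)CC[C@@H](C1)C(C)(C)O
F2 | step 4 | 1-[(5S)-5-(2-hydroxypropan-2-yl)-2-methylcyclohex-1-en-1-yl]ethan-1-one | CC(=O)C1=C(C)CC[C@@H](C1)C(C)(C)O
F3 | step 4 | dimethyl 2-[2-acetyl-4-(2-hydroxypropan-2-yl)-1-methylcyclohexyl]malonate (C10 and C7 as drawn) | CC(=O)C1C[C@@H](C(C)(C)O)CC[C@]1(C)C(C(=O)OC)C(=O)OC
F4 | step 8 | (4Z,4aS,7S,8aS)-7-(2-hydroxypropan-2-yl)-4a-methyl-4-[2,4,6-tris(methoxymethoxy)benzylidene]hexahydronaphthalene-1,3(2H,4H)-dione | COCOc3cc(OCOC)cc(OCOC)c3/C=C1\C(=O)CC(=O)[C@H]2C[C@@H](C(C)(C)O)CC[C@]12C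
F5 | step 8 | C2 tert-butyldimethylsilyl dienol ether of F4 with the free C4 ketone | COCOc3cc(OCOC)cc(OCOC)c3/C=C1\C(O[Si](C)(C)C(C)(C)C)=CC(=O)[C@H]2C[C@@H](C(C)(C)O)CC[C@]12C
F6 | step 10 | 2α-allylic alcohol from 1,2-reduction of 17 | COCOc3cc(OCOC)cc(OCOC)c3/C=C1\[C@@H](O)C[C@@](C)(O[Si](C)(C)C)[C@H]2C[C@@H](C(C)(C)O[Si](C)(C)C)CC[C@]12C
F7 | step 10 | pyridine-2-carboxylate (picolinate) ester of F6 | COCOc3cc(OCOC)cc(OCOC)c3/C=C1\[C@@H](OC(=O)c4ccccn4)C[C@@](C)(O[Si](C)(C)C)[C@H]2C[C@@H](C(C)(C)O[Si](C)(C)C)CC[C@]12C
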